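Ring A is closed last, onto a flat ring B: the C1–C10 bond is made by dearomative para-alkylation of a pentasubstituted phenol. In the target, O7 sits para to the quaternary C10 in ring B, so a C7 phenoxide can attack a C1 bromide tethered through C4 to C5. One operation closes ring A, creates the C10 quaternary stereocentre under chiral ion-pair control and turns the arene into a dienone. In that dienone the C6 methoxy group, the C7 carbonyl and a C9 methyl (latent C11) let every other ring-B stereocentre be set relative to C10. The precursor is a bromoalkyl guaiacol made from 3,4,5-trimethylphenol.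

Key step: step 6

Remark: atoms carry the labdane numbers (C1–C20) they have in the target, also in the aromatic precursors; β is the face of the C10 methyl group (C20), α the opposite face.

**Step 1**
Reactants: 1 3,4,5-trimethylphenol
Product: 2 5-methoxy-1,2,3-trimethylbenzene
Conditions: MeI, K2CO3, acetone, reflux
Reagents that add atoms: iodomethane (CI)
Why: Williamson O-methylation of the phenoxide caps the oxygen that becomes O6 and will later block C6 and serve as an enol ether.

**Step 2**
Reactants: 2 5-methoxy-1,2,3-trimethylbenzene; 3 4-bromobutanoyl chloride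
Product: 4 4-bromo-1-(2-methoxy-4,5,6-trimethylphenyl)butan-1-one
Conditions: AlCl3, CH2Cl2, −10 °C to 0 °C
Reagents that add atoms: none
Why: Friedel–Crafts acylation can only go to one of the two equivalent free positions of symmetric 2, both ortho to the methoxy group, so a single ketone (future C5–C4 bond) should form.

**Step 3**
Reactants: 4 4-bromo-1-(2-methoxy-4,5,6-trimethylphenyl)butan-1-one
Product: 5 2-(5-bromo-2-methylpentan-2-yl)-1-methoxy-3,4,5-trimethylbenzene
Conditions: Me2Zn, TiCl4 (gives Me2TiCl2), CH2Cl2, −40 °C to 0 °C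
Reagents that add atoms: dimethylzinc (C[Zn]C), transferred through Me2TiCl2 (C[Ti](C)(Cl)Cl) formed in the flask
Why: Reetz geminal dimethylation (methyl addition, ionisation of the tertiary benzylic titanium alkoxide, second methyl transfer) should turn the carbonyl into the C4 gem-dimethyl quaternary carbon without touching the primary bromide.

**Step 4**
Reactants: 5 2-(5-bromo-2-methylpentan-2-yl)-1-methoxy-3,4,5-trimethylbenzene
Product: 6 3-(5-bromo-2-methylpentan-2-yl)-2-methoxy-4,5,6-trimethylbenzaldehyde
Conditions: Cl2CHOMe, TiCl4, CH2Cl2, −20 °C to 0 °C; then H2O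
Reagents that add atoms: dichloromethyl methyl ether (COC(Cl)Cl); water (O)
Why: Rieche formylation has only one aryl C–H left to attack (future C7, ortho to the methoxy group), so the regiochemistry is fixed.

**Step 5**
Reactants: 6 3-(5-bromo-2-methylpentan-2-yl)-2-methoxy-4,5,6-trimethylbenzaldehyde
Product: 8 3-(5-bromo-2-methylpentan-2-yl)-2-methoxy-4,5,6-trimethylphenol, via aryl formate 7 (not isolated)
Conditions: mCPBA, CH2Cl2, 0 °C to rt; then HCl (cat.), MeOH, rt
Reagents that add atoms: 3-chloroperoxybenzoic acid (OOC(=O)c1cccc(Cl)c1)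
Why: Baeyer–Villiger (Dakin-type) oxidation with migration of the electron-rich aryl group gives the formate, and acidic methanolysis frees the C7 phenol without ever forming a phenoxide next to the bromide.

**Step 6**
Reactants: 8 3-(5-bromo-2-methylpentan-2-yl)-2-methoxy-4,5,6-trimethylphenol
Product: 9 (4aR)-1-methoxy-3,4,4a,8,8-pentamethyl-5,6,7,8-tetrahydronaphthalen-2(4aH)-one (6-methoxy-12,13,14,15,16-pentanorlabda-5,8-dien-7-one, C10 methyl β)
Conditions: O-allyl-N-(9-anthracenylmethyl)cinchoninium or -cinchonidinium bromide (10 mol %, using the pseudo-enantiomer that gives 4aR), CsOH·H2O, toluene/CH2Cl2, 0.01 M, −40 °C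
Reagents that add atoms: none
Why: Proposed new method: the phenoxide of ring B attacks the primary bromide carbon C1 through its para carbon C10 (para to O7, bearing the C20 methyl) in an SN2 displacement that dearomatises the ring to the cross-conjugated dienone; the racemic base-mediated reaction is the known Winstein–Masamune phenolate para-alkylation (Ar2-6 cyclisation), and the ion-pair version proposed here is closest to cinchona-ammonium phase-transfer alkylation of enolates. Ring A closes 6-exo-tet. The only new stereocentre, C10, is controlled by the chiral ammonium cation paired with O7 beside the C6 methoxy group and the C4 gem-dimethyl unit, which should hold the C1–C3 chain over one face of the arene. The step needs C-alkylation at C10 and not at C6 or at oxygen: C6 carries the methoxy group and lies next to the ion-paired oxygen, O-alkylation would need an eight-membered ring, and the C4 gem-dimethyl group (Thorpe–Ingold effect) favours the six-membered closure. Both pseudo-enantiomeric salts are at hand.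

**Step 7**
Reactants: 9 (4aR)-1-methoxy-3,4,4a,8,8-pentamethyl-5,6,7,8-tetrahydronaphthalen-2(4aH)-one
Product: 11 8α-hydroxy-6-methoxy-12,13,14,15,16-pentanorlabda-5,9(11)-dien-7-one (8-methyl β, exocyclic C9=C11 methylidene), via potassium dienolate 10 (not isolated)
Conditions: KN(SiMe3)2, THF, −78 °C; then 3-phenyl-2-(phenylsulfonyl)oxaziridine, −78 °C; NH4Cl (aq)
Reagents that add atoms: 3-phenyl-2-(phenylsulfonyl)oxaziridine (O=S(=O)(N1OC1c1ccccc1)c1ccccc1)
Why: Only the γ-protons of the C9 methyl can be removed, and the extended dienolate should take oxygen at its α-carbon C8 (Davis enolate hydroxylation), which moves the alkene to C9=C11; attack from the α face, away from the C10 methyl that leans over C8 and C9, sets 8α-OH and 8β-methyl.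

**Step 8**
Reactants: 11 8α-hydroxy-6-methoxy-12,13,14,15,16-pentanorlabda-5,9(11)-dien-7-one
Product: 12 6-methoxy-12,13,14,15,16-pentanorlabda-5,9(11)-diene-7β,8α-diol
Conditions: Zn(BH4)2, Et2O, −20 °C to 0 °C; NH4Cl (aq)
Reagents that add atoms: none
Why: Chelation-controlled 1,2-reduction of the α-hydroxy enone: the zinc chelate between O7 and the 8α-oxygen places the 8β-methyl axial, so hydride should enter from the α face and give the 7β-alcohol, while the fully substituted C5 excludes 1,4-reduction.

**Step 9**
Reactants: 13 prop-2-yn-1-ol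
Product: 15 (E)-3-iodo-2-methylprop-2-en-1-ol, via vinylalane 14 (not isolated)
Conditions: Me3Al, bis(cyclopentadienyl)zirconium dichloride Cp2ZrCl2 (25 mol %), CH2Cl2, 0 °C to rt; then I2, THF, −30 °C to 0 °C
Reagents that add atoms: trimethylaluminium (C[Al](C)C); iodine (II)
Why: Negishi zirconium-catalysed carboalumination adds methyl and aluminium syn across the alkyne, and iodinolysis with retention should give the E vinyl iodide.

**Step 10**
Reactants: 15 (E)-3-iodo-2-methylprop-2-en-1-ol
Product: 16 (E)-3-iodo-2-methylprop-2-enal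
Conditions: MnO2, CH2Cl2, rt
Reagents that add atoms: none
Why: Allylic oxidation with MnO2 is selective for the allylic alcohol and leaves the alkene geometry untouched.

**Step 11**
Reactants: 16 (E)-3-iodo-2-methylprop-2-enal
Product: 17 (E)-1-iodo-2-methylbuta-1,3-diene
Conditions: Ph3PCH3Br, KN(SiMe3)2, THF, −78 °C to 0 °C; used as a solution
Reagents that add atoms: methyltriphenylphosphonium bromide (C[P+](c1ccccc1)(c1ccccc1)c1ccccc1.[Br-])
Why: Wittig methylenation of the aldehyde builds the terminal vinyl group (C14=C15) without affecting the E iodoalkene.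

**Step 12**
Reactants: 12 6-methoxy-12,13,14,15,16-pentanorlabda-5,9(11)-diene-7β,8α-diol; 17 (E)-1-iodo-2-methylbuta-1,3-diene
Product: 19 6-methoxylabda-5,12E,14-triene-7β,8α-diol, via alkylborane 18 (not isolated)
Conditions: 9-BBN (excess, also takes up the two hydroxyl groups), THF, 60 °C; then 17, [1,1'-bis(diphenylphosphino)ferrocene]palladium dichloride Pd(dppf)Cl2 (5 mol %), AsPh3, Cs2CO3, DMF/H2O, rt
Reagents that add atoms: none
Why: Anti-Markovnikov hydroboration from the α face (the axial β-methyls on C8 and C10 shield the β face) sets 9α-H, and B-alkyl Suzuki–Miyaura coupling joins C11 to C12 with retention of the E geometry.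

**Step 13**
Reactants: 19 6-methoxylabda-5,12E,14-triene-7β,8α-diol
Product: 20 7β,8α-dihydroxylabda-12E,14-dien-6-one
Conditions: HCl (0.5 M aq), THF, rt
Reagents that add atoms: water (O)
Why: Acid hydrolysis of the enol ether protonates C5 from the open α face and leaves the C6 ketone, and any C5 epimer should equilibrate through the enol to the more stable trans-decalin (5α-H), which completes a 1,2-carbonyl transposition from C7 to C6.

**Step 14**
Reactants: 20 7β,8α-dihydroxylabda-12E,14-dien-6-one
Product: 21 labda-12E,14-diene-6β,7β,8α-triol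
Conditions: NaBH4, MeOH, 0 °C
Reagents that add atoms: none
Why: In this ketone reduction the axial β approach to C6 is blocked by the syn-axial C10 and C4β methyl groups, so hydride should come from the α face and give the axial 6β-alcohol.

**Step 15**
Reactants: 21 labda-12E,14-diene-6β,7β,8α-triol
Product: 22 7β-acetoxylabda-12E,14-diene-6β,8α-diol (CNP0225877.1)
Conditions: Ac2O, pyridine, 0 °C
Reagents that add atoms: acetic anhydride (CC(=O)OC(C)=O)
Why: Selective acylation should take place at the equatorial secondary 7β-hydroxyl, because the axial 6β-hydroxyl sits under two syn-axial methyl groups and the 8α-hydroxyl is tertiary.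

**Compound list**

1 | 3,4,5-trimethylphenol | Cc1cc(O)cc(C)c1C | starting material
2 | 5-methoxy-1,2,3-trimethylbenzene | COc1cc(C)c(C)c(C)c1 | intermediate
3 | 4-bromobutanoyl chloride | O=C(Cl)CCCBr | starting material
4 | 4-bromo-1-(2-methoxy-4,5,6-trimethylphenyl)butan-1-one | COc1cc(C)c(C)c(C)c1C(=O)CCCBr | intermediate
5 | 2-(5-bromo-2-methylpentan-2-yl)-1-methoxy-3,4,5-trimethylbenzene | COc1cc(C)c(C)c(C)c1C(C)(C)CCCBr | intermediate
6 | 3-(5-bromo-2-methylpentan-2-yl)-2-methoxy-4,5,6-trimethylbenzaldehyde | COc1c(C=O)c(C)c(C)c(C)c1C(C)(C)CCCBr | intermediate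
7 | 3-(5-bromo-2-methylpentan-2-yl)-2-methoxy-4,5,6-trimethylphenyl formate | COc1c(OC=O)c(C)c(C)c(C)c1C(C)(C)CCCBr | intermediate (not isolated)
8 | 3-(5-bromo-2-methylpentan-2-yl)-2-methoxy-4,5,6-trimethylphenol | COc1c(O)c(C)c(C)c(C)c1C(C)(C)CCCBr | intermediate
9 | (4aR)-1-methoxy-3,4,4a,8,8-pentamethyl-5,6,7,8-tetrahydronaphthalen-2(4aH)-one (C10 methyl β) | CC1=C(C)C(=O)C(OC)=C2C(C)(C)CCC[C@@]21C | intermediate
10 | potassium dienolate of 9 (O7 enolate, C7=C8 and exocyclic C9=C11) | C=C1C(C)=C([O-])C(OC)=C2C(C)(C)CCC[C@@]21C.[K+] | intermediate (not isolated)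
11 | 8α-hydroxy-6-methoxy-12,13,14,15,16-pentanorlabda-5,9(11)-dien-7-one (8-methyl β) | C=C1[C@](C)(O)C(=O)C(OC)=C2C(C)(C)CCC[C@@]21C | intermediate
12 | 6-methoxy-12,13,14,15,16-pentanorlabda-5,9(11)-diene-7β,8α-diol | C=C1[C@](C)(O)[C@@H](O)C(OC)=C2C(C)(C)CCC[C@@]21C | intermediate
13 | prop-2-yn-1-ol | C#CCO | starting material
14 | (E)-vinylalane, dimethylaluminium alkoxide of 3-(dimethylalumanyl)-2-methylprop-2-en-1-ol | C[Al](C)OC/C(C)=C/[Al](C)C | intermediate (not isolated)
15 | (E)-3-iodo-2-methylprop-2-en-1-ol | OC/C(C)=C/I | intermediate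
16 | (E)-3-iodo-2-methylprop-2-enal | O=C/C(C)=C/I | intermediate
17 | (E)-1-iodo-2-methylbuta-1,3-diene | C=C/C(C)=C/I | intermediate
18 | 11-(9-borabicyclo[3.3.1]nonan-9-yl)-6-methoxy-12,13,14,15,16-pentanorlabd-5-ene-7β,8α-diol (9α-H) | C1CCC2CCCC1B2C[C@H]1[C@](C)(O)[C@@H](O)C(OC)=C2C(C)(C)CCC[C@@]21C | intermediate (not isolated)
19 | 6-methoxylabda-5,12E,14-triene-7β,8α-diol | C=C/C(C)=C/C[C@H]1[C@](C)(O)[C@@H](O)C(OC)=C2C(C)(C)CCC[C@@]21C | intermediate
20 | 7β,8α-dihydroxylabda-12E,14-dien-6-one (5α-H) | C=C/C(C)=C/C[C@H]1[C@](C)(O)[C@@H](O)C(=O)[C@H]2C(C)(C)CCC[C@@]21C | intermediate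
21 | labda-12E,14-diene-6β,7β,8α-triol | C=C/C(C)=C/C[C@H]1[C@](C)(O)[C@@H](O)[C@@H](O)[C@H]2C(C)(C)CCC[C@@]21C | intermediate
22 | 7β-acetoxylabda-12E,14-diene-6β,8α-diol (CNP0225877.1) | C=C/C(C)=C/C[C@H]1[C@](C)(O)[C@@H](OC(C)=O)[C@@H](O)[C@H]2C(C)(C)CCC[C@@]21C | target

Total step count: 15. Longest linear sequence: 12 steps (steps 1–8 and 12–15); steps 9–11 form the side-chain branch.

**Steps most likely to fail**

Step 6 (proposed new method). The ion pair may discriminate the two faces of the remote para carbon poorly, or an uncatalysed interfacial alkylation may erode the enantiomeric purity. The fallback sets out from 8: t-BuOK in t-BuOH/THF at 50 °C (the known racemic phenolate para-alkylation) should give the racemic dienone F1. Preparative chromatography on a chiral stationary phase (amylose tris(3,5-dimethylphenylcarbamate)) then delivers the (4aR) enantiomer, which is 9, where the route is rejoined.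

Step 7. The oxidant may be captured at the γ-carbon C11 instead of C8, or the facial bias at C8 may be too small. The fallback sets out from 9: nucleophilic epoxidation of the C8=C9 enone with t-BuOOH and benzyltrimethylammonium hydroxide in THF should give, from the α face, the 8α,9α-epoxy ketone F2. Diethylaluminium 2,2,6,6-tetramethylpiperidide in toluene at 0 °C then removes a C11 proton and opens the C9–O bond (epoxide to allylic alcohol isomerisation), which returns to the route at 11.

Step 12. Hydroboration of the alkene flanked by two quaternary carbons may be too slow with 9-BBN, and the hindered alkylborane may transmetallate slowly or lose boron by protonation. The fallback sets out from 12: BH3·THF at 0 °C followed by NaOH/H2O2 should give the primary alcohol F3 (9α-H), and I2, PPh3 and imidazole convert it into the primary iodide F4. A reductive cross-electrophile coupling of F4 and 17 (NiI2, 4,4'-di-tert-butyl-2,2'-bipyridine, Zn, N,N-dimethylacetamide, rt) returns to the route at 19.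

**Further compounds**

F1 | step 6 | racemic 1-methoxy-3,4,4a,8,8-pentamethyl-5,6,7,8-tetrahydronaphthalen-2(4aH)-one | CC1=C(C)C(=O)C(OC)=C2C(C)(C)CCCC21C
F2 | step 7 | 8α,9α-epoxy-6-methoxy-12,13,14,15,16-pentanorlabd-5-en-7-one | C[C@@]12O[C@]1(C)C(=O)C(OC)=C3C(C)(C)CCC[C@]23C
F3 | step 12 | 6-methoxy-12,13,14,15,16-pentanorlabd-5-ene-7β,8α,11-triol (9α-H) | OC[C@H]1[C@](C)(O)[C@@H](O)C(OC)=C2C(C)(C)CCC[C@@]21C
F4 | step 12 | 11-iodo-6-methoxy-12,13,14,15,16-pentanorlabd-5-ene-7β,8α-diol (9α-H) | IC[C@H]1[C@](C)(O)[C@@H](O)C(OC)=C2C(C)(C)CCC[C@@]21C
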